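Compound numbers are those of the steps and of the compound list; locants C1–C7, O2, O8 and C1'–C6' are those of the target throughout.

## Analysis of the target

The target 43 is a 2,8-dioxabicyclo[3.2.1]octane. A tetrahydrofuran ring (O8, C1, C7, C6, C5) and a 1,3-dioxane ring (C1, O2, C3, C4, C5, O8) share the ketal carbon C1, the bridging oxygen O8 and the bridgehead C5. The core has four stereocentres, C1 (S), C3 (S), C4 (S) and C5 (R). C3, C4 and C5 are contiguous, C4 and C5 are tetrasubstituted and oxygen-bearing, and C1 is tied to C5 by the bicycle, so fixing C5 fixes C1. In the chair of the dioxane ring the C3 carboxyl is equatorial, the C4 hydroxyl axial and the C4 carboxyl equatorial; the C3 epimer would push its carboxyl into the C6–C7 bridge. The fifth stereocentre, C5' (S), lies beyond an (E)-trisubstituted C3'=C4' alkene and cannot be controlled from the core, so it has to come from the chiral pool. Sensitive points are the ketal, three carboxyl groups (two on tetrasubstituted carbons), a tertiary hydroxyl β to two of them (retro-aldol), the epimerisable C3–H, and an alkene that is open to electrophiles and to hydrogenation. The hard part is the C3–C4–C5 triad together with closing the ketal in the [3.2.1] mode and in no other. The feature the strategy rests on is that C5 is fully substituted and bound to O8: as an exocyclic methylene carbon it lies γ,δ to a C1 ketone, so the ketone oxygen can become O8 while the C3 hydroxyl becomes O2, and C5 is set from C3 and C4.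

## Retrosynthetic reasoning

**Unmasking.** 43 is taken back, through the carbinol triester 42, to the trimethyl ester C4 triethylsilyl ether 41. No skeletal bond is cut. The acids and the tertiary hydroxyl stay hidden because the organozinc coupling before it tolerates neither, and methyl esters are the form in which C3 and C4 arrive from the chiral pool. The forward step must remove one hindered silyl ether and hydrolyse three esters without touching the ketal, C3–H or the alkene; the core carries no acyl side chain, so plain saponification is admissible.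

**C2'–C3'.** 41 is cut between the sp3 carbon C2' and the alkene carbon C3' into the primary iodide 28 and the (E)-alkenyl iodide 39, joined by a Negishi coupling through organozinc 40. A metal at C1' would sit β to the two ketal oxygens and eliminate; in 40 they are γ. The cut also keeps the electron-rich trisubstituted alkene away from the selenium electrophile, the peracid, the chlorite oxidation and the hydrogenolysis that come earlier. The gain is convergence, with the alkene geometry fixed in 39 and transferred with retention.

**C5 carboxyl and C2' iodide.** 28 goes back to selenide 21. The C5 ester carbon is the former alkene terminus and arrives as a phenylselanylmethyl group; the iodide is a benzyl-protected alcohol. Forward: seleno-Pummerer rearrangement (21 to 23 through selenoxide 22), release of aldehyde 24, oxidation to acid 25, methylation to 26, hydrogenolysis to 27 and iodination to 28. C5 is fully substituted, so selenoxide 22 has no β-hydrogen and cannot undergo syn-elimination; the Pummerer path is therefore the one open to it.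

**Key disconnection, C5–O8 and C1–O2.** Both rings of 21 are opened at once, giving keto alkene 17 and the selenium electrophile 18. These two C–O bonds are chosen because they are the only ring bonds whose formation can be triggered at an alkene and funnelled by reversibility. The forward cascade has to pick C5 over the methylene carbon, O8 and O3 over every other oxygen, and one C5 configuration out of two; the last follows from C3 and C4, which are already in place. Two rings and two stereocentres are gained from an open chain with only two stereocentres.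

**Protecting-group pattern of 17.** 17 is traced through dithiane 16, bis-silyl ether 15 and diol 14 to acetonide 13.
- O4 must be capped in 17: a free C4 hydroxyl is δ to the C1 ketone and would close a six-membered hemiketal, and with O3 an internal ketal bridging O3 and O4.
- O3 must be free, since it becomes O2.
- C1 travels as a 1,3-dithiane and the primary oxygen as a benzyl ether. The electron-poor acetonide of 13 needs strong aqueous acid, which would also open an O,O-ketal or a silyl ether, and a ketone freed next to the diol would be trapped at once.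
- Triethylsilyl is preferred to a smaller silyl group because it has to outlast the acid of the key step and nine further steps.

**C5=CH2 and C4–C5.** 13 goes back by carbonyl methylenation to ketone 12, by oxidation to aldol adduct 11, and by cutting C4–C5 to aldehyde 8 and enolate 10 of the C2-symmetric (4S,5S)-dioxolane diester 9. This bond is cut because 9 supplies C3 with the correct configuration and its enolate takes electrophiles anti to the neighbouring ester, which is the C4 configuration required. The C5 carbinol of 11 need not be controlled, since C5 becomes trigonal.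

**The C1 linchpin.** Aldehyde 8 comes from acetal 7, and 7 from two successive alkylations of 1 (through 3 and 6) with bromides 2 and 5. C1 is thus an acyl-anion equivalent, and the same dithiane later serves as the acid-stable mask.

**Side chain.** 39 is derived by hydrozirconation–iodination (through 38) from methylalkyne 37, which places iodine on the methyl-bearing carbon trans to C5'. 37 comes from aldehyde 34 by dibromo-olefination (35) and alkynylation–methylation (through 36). 34 comes from ester 33, and 33 from a Negishi coupling of zinc reagent 32 (from iodide 30) with 31. In 29 the hydroxymethyl arm becomes the benzyl group and the ester arm becomes the alkyne; this assignment turns the (S) centre of 29 into C5' (S).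

## Alternatives that were turned down

**Alternative 1: oxepene by olefinic ester cyclisation, then transannular ketalisation.**
- Disconnection: the C1=C7 bond of the seven-membered enol ether A1 (O2, C3, C4, C5, C6, C7, C1); C1–O8 is made afterwards.
- Forward key step: the open-chain ester A2 carries the complete side-chain acid on O3 and an allyl group on C5. A titanium alkylidene of the Takai–Utimoto type exchanges with the terminal alkene and then olefinates the O3 acyl carbonyl, closing A1. Acid would then protonate C7, let the C5 oxygen close on C1 and cleave the tert-butyl esters.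
- For it: it is the most convergent plan. The side chain enters by esterification, C1 and the C5 carboxyl are at their final oxidation levels, and A1 is about two operations from 43. On convergence and on the length of the endgame it is clearly stronger than the chosen route, which needs eight steps after its key step.
- Against it: A2 must already hold C5 as a tetrasubstituted stereocentre next to C4. Adding enolate 10 to an α-keto ester gives no dependable facial control at the ketone, and a wrong C5 cannot be corrected later. The titanium reagent has to pick one of four ester carbonyls and close a seven-membered ring flanked by two tetrasubstituted carbons. Simple alkylidenation to an acyclic enol ether is the usual competitor and would call for a separate enol-ether ring-closing metathesis.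
- Comparison: the chosen route gives up convergence but gets C5 from C3 and C4 by a self-correcting closure, uses favourable five- and six-membered closures, and takes only two stereocentres from the pool.

**Alternative 2: epoxysuccinate opened by the C1 hemiketal oxygen.**
- Disconnection: O2–C3 (epoxide opening) and C1–O8 (hemiketal) of the triester A3.
- Forward key step: the C5 hydroxy ketone A4 closes to its five-membered hemiketal; the hemiketal hydroxyl attacks C3 of the C3–C4 epoxide with inversion, closing the dioxane ring and releasing the C4 hydroxyl.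
- For it: A3 is one hydrolysis from 43 (it is the same compound as 42), the side chain and every oxidation level are in place, and no protecting group is needed on the core. Its endgame is shorter than that of the chosen route.
- Against it: backside attack needs O2, C3 and the epoxide oxygen on C4 antiperiplanar. In the product chair the C4 oxygen is axial and gauche to O2–C3, so the closure must pass through a boat-like dioxane. An epoxide flanked by two esters is a poor electrophile under acid. The nucleophile is a tertiary hemiketal hydroxyl present in small amount, and only one anomer can reach. The C5 hydroxyl can lactonise onto a neighbouring ester, and base invites retro-aldol cleavage. A4 itself needs three stereocentres, two of them tetrasubstituted, without the help of 9.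
- Comparison: the chosen closure has a transition-state geometry that matches the product chair and draws its stereochemistry from 9; it pays with a longer endgame.

**Alternative 3: ester-derived carbonyl ylide and a two-carbon dipolarophile.**
- Disconnection: C5–O8, C5–C6 and C1–C7 of the bicyclic alkene A5.
- Forward key step: a dirhodium carboxylate catalyst decomposes the C5 diazo ester A6. The carbonyl oxygen of the O3 acyl group closes on the carbenoid to a six-membered carbonyl ylide, which adds across the alkyne A7 to give A5 with the sulfone on C7.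
- For it: one step makes two C–C bonds, one C–O bond and both rings, and the C5 carboxyl is at the right oxidation level from the start. After A5 only reduction of C6=C7 and desulfonylation stand before the same stub elaboration, about two steps fewer than the C5 redox work of the chosen route. In bond and oxidation economy it is as strong or stronger.
- Against it: an ester carbonyl is a weak donor towards the carbenoid. The carbenoid at C5 next to tetrasubstituted C4 can escape by 1,2-shift or by closing onto the C3 ester carbonyl (a five-membered ylide). The alkoxy-substituted ylide is short-lived and must be caught intermolecularly. Its facial selectivity is steric and not tether-enforced. The diazo group has to be installed on a carbon that simple diazo transfer does not reach.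
- Comparison: the chosen key step is intramolecular at every stage and corrects its own errors through reversibility; the price is the oxidation-state adjustment at C5.

Key step: step 10

Remark on the chemistry: 9 is taken as the commercial acetonide of dimethyl D-tartrate ((S,S) series). Aldol adduct 11 is carried as both C5 carbinol epimers, because C5 becomes trigonal in step 5.

## Steps

Step 1
Reactants: 1 1,3-dithiane; 2 benzyl 2-bromoethyl ether
Product: 4 2-[2-(benzyloxy)ethyl]-1,3-dithiane, via 2-lithio-1,3-dithiane 3 (not isolated)
Conditions: n-BuLi, THF, −30 °C; then 2, −78 °C → rt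
Reagents that add atoms: none
Why: Corey–Seebach alkylation: deprotonation of 1 gives the acyl-anion equivalent 3, which displaces the primary bromide of 2 by SN2; the less hindered parent anion is paired with the less reactive β-alkoxy bromide.

Step 2
Reactants: 4 2-[2-(benzyloxy)ethyl]-1,3-dithiane; 5 2-(2-bromoethyl)-1,3-dioxolane
Product: 7 2-[2-(benzyloxy)ethyl]-2-[2-(1,3-dioxolan-2-yl)ethyl]-1,3-dithiane, via lithiated dithiane 6 (not isolated)
Conditions: n-BuLi, THF, −20 °C; then 5, −78 °C → rt
Reagents that add atoms: none
Why: Second Corey–Seebach alkylation with an unhindered primary bromide; in anion 6 the benzyloxy group is γ to the carbanion, so β-elimination is not possible.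

Step 3
Reactants: 7 2-[2-(benzyloxy)ethyl]-2-[2-(1,3-dioxolan-2-yl)ethyl]-1,3-dithiane
Product: 8 3-{2-[2-(benzyloxy)ethyl]-1,3-dithian-2-yl}propanal
Conditions: 1 M HCl, THF, rt
Reagents that add atoms: water, O
Why: Acid-catalysed hydrolysis of the O,O-acetal; the S,S-acetal and the benzyl ether are inert to dilute aqueous acid, which is what separates the two masked carbonyl groups.

Step 4
Reactants: 9 dimethyl (4S,5S)-2,2-dimethyl-1,3-dioxolane-4,5-dicarboxylate; 8 3-{2-[2-(benzyloxy)ethyl]-1,3-dithian-2-yl}propanal
Product: 11 dimethyl (4R,5S)-4-(3-{2-[2-(benzyloxy)ethyl]-1,3-dithian-2-yl}-1-hydroxypropyl)-2,2-dimethyl-1,3-dioxolane-4,5-dicarboxylate (both carbinol epimers), via lithium enolate 10 (not isolated)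
Conditions: LDA, THF/DMPU, −78 °C; then 8, −78 °C; AcOH quench at −78 °C
Reagents that add atoms: none
Why: Aldol addition of the tartrate acetonide enolate, kept at −78 °C because 10 is prone to β-elimination. The aldehyde approaches the enolate face anti to the ester on the neighbouring ring carbon, which sets C4 (new carbon substituent trans to the C3 ester, the two esters cis); C3 is untouched and the carbinol centre is erased in step 5.

Step 5
Reactants: 11 aldol adduct (both carbinol epimers)
Product: 12 dimethyl (4S,5S)-4-(3-{2-[2-(benzyloxy)ethyl]-1,3-dithian-2-yl}propanoyl)-2,2-dimethyl-1,3-dioxolane-4,5-dicarboxylate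
Conditions: Dess–Martin periodinane, CH2Cl2 (dry), 0 °C → rt
Reagents that add atoms: none
Why: Dess–Martin oxidation of a hindered secondary alcohol under neutral conditions, which avoids base-induced retro-aldol; in dry solvent the dithiane is not attacked, and both epimers of 11 converge on one ketone.

Step 6
Reactants: 12 C5 ketone
Product: 13 dimethyl (4R,5S)-4-(4-{2-[2-(benzyloxy)ethyl]-1,3-dithian-2-yl}but-1-en-2-yl)-2,2-dimethyl-1,3-dioxolane-4,5-dicarboxylate
Conditions: Cp2TiMe2 (2 equiv), toluene, 65 °C, dark
Reagents that add atoms: dimethyltitanocene Cp2TiMe2, C[Ti](C)(C1C=CC=C1)C2C=CC=C2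
Why: Petasis methylenation: thermally generated Cp2Ti=CH2 converts the ketone by [2+2] addition and cycloreversion. The reagent is non-basic, so neither enolisation towards C6 nor retro-Claisen cleavage of the β-keto ester occurs, and ketones react ahead of esters.

Step 7
Reactants: 13 methylene acetonide
Product: 14 dimethyl (2R,3S)-2-(4-{2-[2-(benzyloxy)ethyl]-1,3-dithian-2-yl}but-1-en-2-yl)-2,3-dihydroxybutanedioate
Conditions: TFA/H2O (4:1), 0 °C → rt
Reagents that add atoms: none
Why: Acid hydrolysis of the electron-poor acetonide. The dithiane, the benzyl ether and the methyl esters are stable to aqueous TFA, and the C5 alkene is deactivated towards protonation by the adjacent C4 with its oxygen and ester.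

Step 8
Reactants: 14 C3,C4 diol
Product: 16 dimethyl (2R,3S)-2-(4-{2-[2-(benzyloxy)ethyl]-1,3-dithian-2-yl}but-1-en-2-yl)-3-hydroxy-2-[(triethylsilyl)oxy]butanedioate, via bis(triethylsilyl) ether 15 (not isolated)
Conditions: TESOTf, 2,6-lutidine, CH2Cl2, 0 °C → rt; work-up; crude 15: PPTS, MeOH, 0 °C
Reagents that add atoms: triethylsilyl trifluoromethanesulfonate, CC[Si](CC)(CC)OS(=O)(=O)C(F)(F)F
Why: Exhaustive silylation with the silyl triflate, the reagent class that reaches the tertiary C4 hydroxyl, followed by acid methanolysis of the less hindered secondary silyl ether. Acid is used and not base, so that silyl migration from O4 to an O3 alkoxide cannot occur.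

Step 9
Reactants: 16 C4 silyl ether C3 carbinol dithiane
Product: 17 dimethyl (2R,3S)-2-[7-(benzyloxy)-5-oxohept-1-en-2-yl]-3-hydroxy-2-[(triethylsilyl)oxy]butanedioate
Conditions: MeI, CaCO3, MeCN/H2O (9:1), 45 °C
Reagents that add atoms: water, O
Why: Alkylative dithiane hydrolysis (S-methylation, ring opening to a thionium ion, capture by water). The buffered neutral medium spares the alkene, the silyl ether and the free hydroxyl and avoids β-elimination of benzyl alcohol from the β-alkoxy ketone.

Step 10
Reactants: 17 dimethyl (2R,3S)-2-[7-(benzyloxy)-5-oxohept-1-en-2-yl]-3-hydroxy-2-[(triethylsilyl)oxy]butanedioate; 18 phenylselenenyl chloride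
Product: 21 dimethyl (1R,3S,4S,5R)-1-[2-(benzyloxy)ethyl]-5-[(phenylselanyl)methyl]-4-[(triethylsilyl)oxy]-2,8-dioxabicyclo[3.2.1]octane-3,4-dicarboxylate, via seleniranium chloride 19 (not isolated), via oxocarbenium chloride 20 (not isolated)
Conditions: 18 (1.1 equiv), CH2Cl2, −78 °C → −20 °C; aq. NaHCO3 quench
Reagents that add atoms: none
Why: Mechanism: 18 adds reversibly to the C5 methylene to give seleniranium ion 19, the C1 carbonyl oxygen opens it at the tertiary carbon C5 to give the tetrahydrofuranylium ion 20 (C5–O8), and the C3 hydroxyl adds to C1 of 20 (C1–O2) with loss of HCl. The closest known reaction type is electrophile-induced cycloketalisation, that is seleno- or halo-etherification of a γ,δ-unsaturated ketone with carbonyl-oxygen participation and capture of the oxocarbenium ion by an internal hydroxyl. The tetrahydrofuran ring closes 5-exo (the breaking C5–Se bond lies outside the new ring); the 1,3-dioxane ring closes 6-endo-trig with respect to C1=O8, because O8 is a member of the new ring. C5 is controlled by C3 and C4 through the tether: formation of 19 and of 20 is reversible, and only the C5 epimer of 20 whose chair-like closure keeps the C3 ester equatorial (C4 silyloxy axial, C4 ester equatorial) closes readily, whereas the other would have to drive the C3 ester axially into the C6–C7 bridge, so material should drain through the (5R) ion. C1 is not free: once C5 is set, O2 can reach C1 only from the face on which C4 sits, which gives the single ketal configuration of 21. The regioselectivity needed is attack at C5 and not at the methylene carbon; it is secured by Markovnikov opening of the unsymmetrical seleniranium ion and by ring size, since O3 or the C4 ester carbonyl attacking C5 would close four-membered rings. The chemoselectivity needed is that only O8 and O3 take part; it is secured by the silyl ether on O4 (no six-membered hemiketal, no [2.2.1] ketal), by the absence of a second alkene in the benzyloxyethyl stub, and by the low temperature, which keeps α-selenenylation of the ketone and acid cleavage of the silyl ether slower than the cascade.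

Step 11
Reactants: 21 C5 phenylselanylmethyl ketal
Product: 23 dimethyl (1R,3S,4S,5R)-5-[acetoxy(phenylselanyl)methyl]-1-[2-(benzyloxy)ethyl]-4-[(triethylsilyl)oxy]-2,8-dioxabicyclo[3.2.1]octane-3,4-dicarboxylate (both epimers at the new carbon), via selenoxide 22 (not isolated)
Conditions: mCPBA (1.05 equiv), CH2Cl2, −78 °C; then Ac2O, NaOAc, 60 °C
Reagents that add atoms: 3-chloroperbenzoic acid (oxygen of 22, which may be carried into the acetoxy group), OOC(=O)c1cccc(Cl)c1; acetic anhydride, CC(=O)OC(C)=O
Why: Selenium is oxidised faster than any other site, and the selenoxide then undergoes the seleno-Pummerer rearrangement (O-acetylation, loss of an α-proton, acetate capture at carbon). The carbon β to selenium is the fully substituted C5, so selenoxide syn-elimination is impossible.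

Step 12
Reactants: 23 α-acetoxy selenide
Product: 24 dimethyl (1R,3S,4S,5R)-1-[2-(benzyloxy)ethyl]-5-formyl-4-[(triethylsilyl)oxy]-2,8-dioxabicyclo[3.2.1]octane-3,4-dicarboxylate
Conditions: K2CO3, MeOH, 0 °C
Reagents that add atoms: none
Why: Methanolysis of the acetate frees a hemiselenoacetal, which collapses to the aldehyde with loss of benzeneselenolate; the aldehyde has no α-hydrogen and cannot epimerise.

Step 13
Reactants: 24 C5 aldehyde
Product: 25 (1R,3S,4S,5R)-1-[2-(benzyloxy)ethyl]-3,4-bis(methoxycarbonyl)-4-[(triethylsilyl)oxy]-2,8-dioxabicyclo[3.2.1]octane-5-carboxylic acid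
Conditions: NaClO2, NaH2PO4, 2-methylbut-2-ene, t-BuOH/H2O, rt
Reagents that add atoms: sodium chlorite, [Na+].[O-]Cl=O
Why: Pinnick oxidation: chlorous acid adds to the aldehyde and fragments to the acid; it is mild, little affected by the neopentyl environment, and the scavenger removes hypochlorous acid.

Step 14
Reactants: 25 C5 carboxylic acid
Product: 26 trimethyl (1R,3S,4S,5R)-1-[2-(benzyloxy)ethyl]-4-[(triethylsilyl)oxy]-2,8-dioxabicyclo[3.2.1]octane-3,4,5-tricarboxylate
Conditions: TMSCHN2, toluene/MeOH, 0 °C
Reagents that add atoms: (trimethylsilyl)diazomethane, C[Si](C)(C)C=[N+]=[N-]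
Why: O-Methylation of the carboxylate by a diazoalkane (proton transfer, then SN2 at the methyl carbon); the hindered carboxyl carbon itself is never attacked.

Step 15
Reactants: 26 benzyl ether triester
Product: 27 trimethyl (1R,3S,4S,5R)-1-(2-hydroxyethyl)-4-[(triethylsilyl)oxy]-2,8-dioxabicyclo[3.2.1]octane-3,4,5-tricarboxylate
Conditions: H2 (1 atm), Pd/C, EtOAc, rt
Reagents that add atoms: none
Why: Hydrogenolysis of the benzyl ether; the molecule holds no alkene at this stage, selenium left four steps earlier, and a non-protic solvent keeps the silyl ether.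

Step 16
Reactants: 27 primary alcohol
Product: 28 trimethyl (1R,3S,4S,5R)-1-(2-iodoethyl)-4-[(triethylsilyl)oxy]-2,8-dioxabicyclo[3.2.1]octane-3,4,5-tricarboxylate
Conditions: I2, PPh3, imidazole, CH2Cl2, 0 °C → rt
Reagents that add atoms: iodine, II
Why: Appel-type iodination: the alkoxyphosphonium ion is displaced by iodide at the primary carbon; esters, ketal and tertiary silyl ether are inert.

Step 17
Reactants: 29 methyl (S)-3-hydroxy-2-methylpropanoate
Product: 30 methyl (R)-3-iodo-2-methylpropanoate
Conditions: I2, PPh3, imidazole, CH2Cl2, 0 °C → rt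
Reagents that add atoms: iodine, II
Why: Appel-type iodination at the primary carbon under buffered conditions; the stereocentre is not a reacting atom (the descriptor changes by priority only), and the absence of strong base avoids elimination to the methacrylate.

Step 18
Reactants: 30 methyl (R)-3-iodo-2-methylpropanoate; 31 iodobenzene
Product: 33 methyl (S)-2-methyl-3-phenylpropanoate, via organozinc iodide 32 (not isolated)
Conditions: Zn dust (activated with 1,2-dibromoethane and TMSCl), DMF, rt; then 31, Pd2(dba)3, P(o-tol)3, rt → 50 °C
Reagents that add atoms: none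
Why: Zinc insertion gives a β-zincio ester that has no leaving group to eliminate and is not basic enough to epimerise the α-centre. Negishi coupling (oxidative addition of 31 to zerovalent palladium, transmetalation, reductive elimination) then forms the benzyl C–C bond.

Step 19
Reactants: 33 methyl (S)-2-methyl-3-phenylpropanoate
Product: 34 (2S)-2-methyl-3-phenylpropanal
Conditions: DIBAL-H (1.05 equiv), CH2Cl2, −78 °C; MeOH, then aq. potassium sodium tartrate
Reagents that add atoms: none
Why: Partial reduction of the ester: the aluminium hemiacetal is stable at −78 °C and releases the aldehyde only on work-up. The aldehyde is used at once to protect the α-stereocentre.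

Step 20
Reactants: 34 (2S)-2-methyl-3-phenylpropanal
Product: 35 [(2S)-4,4-dibromo-2-methylbut-3-en-1-yl]benzene
Conditions: CBr4, PPh3, CH2Cl2, 0 °C
Reagents that add atoms: carbon tetrabromide, BrC(Br)(Br)Br
Why: First stage of the Corey–Fuchs sequence, a Wittig-type reaction of the dibromomethylene ylide under essentially neutral conditions that leave the α-stereocentre intact.

Step 21
Reactants: 35 [(2S)-4,4-dibromo-2-methylbut-3-en-1-yl]benzene
Product: 37 [(2S)-2-methylpent-3-yn-1-yl]benzene, via lithium acetylide 36 (not isolated)
Conditions: n-BuLi (2.1 equiv), THF, −78 °C; then MeI, −78 °C → rt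
Reagents that add atoms: iodomethane, CI
Why: Second stage of the Corey–Fuchs sequence: bromine–lithium exchange, rearrangement of the carbenoid to the alkyne and deprotonation give 36, which is C-methylated. The stereocentre is propargylic and not acidic enough to be touched.

Step 22
Reactants: 37 [(2S)-2-methylpent-3-yn-1-yl]benzene
Product: 39 [(2S,3E)-4-iodo-2-methylpent-3-en-1-yl]benzene, via alkenylzirconocene chloride 38 (not isolated)
Conditions: Cp2Zr(H)Cl (excess), THF, 50 °C; then I2, 0 °C
Reagents that add atoms: iodine, II
Why: Hydrozirconation is a syn addition of Zr–H. With excess hydride and gentle heating the regioisomers equilibrate and place zirconium on the less hindered, methyl-bearing carbon, and iodinolysis with retention gives the (E)-iodide with iodine trans to C5'.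

Step 23
Reactants: 28 primary iodide of the core; 39 (E)-alkenyl iodide
Product: 41 trimethyl (1S,3S,4S,5R)-1-[(3E,5S)-3,5-dimethyl-6-phenylhex-3-en-1-yl]-4-[(triethylsilyl)oxy]-2,8-dioxabicyclo[3.2.1]octane-3,4,5-tricarboxylate, via organozinc iodide 40 (not isolated)
Conditions: Zn dust (activated with 1,2-dibromoethane and TMSCl), DMF, rt; then 39, Pd2(dba)3, P(o-tol)3, rt → 40 °C
Reagents that add atoms: none
Why: Negishi sp3–sp2 coupling: zinc inserts into the primary iodide to give 40, whose oxygens are γ to the metal and cannot be eliminated, and the alkenyl iodide couples with retention of the (E) geometry. Esters, ketal and silyl ether are tolerated by the organozinc.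

Step 24
Reactants: 41 trimethyl ester C4 silyl ether
Product: 43 (1S,3S,4S,5R)-1-[(3E,5S)-3,5-dimethyl-6-phenylhex-3-en-1-yl]-4-hydroxy-2,8-dioxabicyclo[3.2.1]octane-3,4,5-tricarboxylic acid (target), via C4 carbinol triester 42 (not isolated)
Conditions: HF·pyridine, THF, 0 °C → rt; then LiOH, THF/MeOH/H2O, 50 °C; aq. HCl to pH 2
Reagents that add atoms: lithium hydroxide (one oxygen of each carboxyl group), [Li+].[OH-]
Why: Fluoride cleavage of the tertiary silyl ether, then saponification of the three methyl esters by acyl–oxygen cleavage. The equatorial C3 carboxylate is the thermodynamically preferred epimer, and the ketal and the alkene are stable to hydroxide.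

## Compound list

1 | 1,3-dithiane | C1CSCSC1 | starting material
2 | benzyl 2-bromoethyl ether | BrCCOCc1ccccc1 | starting material
3 | 2-lithio-1,3-dithiane | [Li]C1SCCCS1 | intermediate
4 | 2-[2-(benzyloxy)ethyl]-1,3-dithiane | C(COCc1ccccc1)C1SCCCS1 | intermediate
5 | 2-(2-bromoethyl)-1,3-dioxolane | BrCCC1OCCO1 | starting material
6 | 2-[2-(benzyloxy)ethyl]-2-lithio-1,3-dithiane | [Li]C1(CCOCc2ccccc2)SCCCS1 | intermediate
7 | 2-[2-(benzyloxy)ethyl]-2-[2-(1,3-dioxolan-2-yl)ethyl]-1,3-dithiane | C(COCc1ccccc1)C1(CCC2OCCO2)SCCCS1 | intermediate
8 | 3-{2-[2-(benzyloxy)ethyl]-1,3-dithian-2-yl}propanal | O=CCCC1(CCOCc2ccccc2)SCCCS1 | intermediate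
9 | dimethyl (4S,5S)-2,2-dimethyl-1,3-dioxolane-4,5-dicarboxylate (acetonide of dimethyl D-tartrate) | COC(=O)[C@H]1OC(C)(C)O[C@@H]1C(=O)OC | starting material
10 | lithium enolate of 9 (enolised at the future C4, C3 centre unchanged) | COC(O[Li])=C1OC(C)(C)O[C@@H]1C(=O)OC | intermediate
11 | dimethyl (4R,5S)-4-(3-{2-[2-(benzyloxy)ethyl]-1,3-dithian-2-yl}-1-hydroxypropyl)-2,2-dimethyl-1,3-dioxolane-4,5-dicarboxylate, both carbinol epimers | OC(CCC2(CCOCc3ccccc3)SCCCS2)[C@@]1(C(=O)OC)OC(C)(C)O[C@@H]1C(=O)OC | intermediate
12 | dimethyl (4S,5S)-4-(3-{2-[2-(benzyloxy)ethyl]-1,3-dithian-2-yl}propanoyl)-2,2-dimethyl-1,3-dioxolane-4,5-dicarboxylate | O=C(CCC2(CCOCc3ccccc3)SCCCS2)[C@@]1(C(=O)OC)OC(C)(C)O[C@@H]1C(=O)OC | intermediate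
13 | dimethyl (4R,5S)-4-(4-{2-[2-(benzyloxy)ethyl]-1,3-dithian-2-yl}but-1-en-2-yl)-2,2-dimethyl-1,3-dioxolane-4,5-dicarboxylate | C=C(CCC2(CCOCc3ccccc3)SCCCS2)[C@@]1(C(=O)OC)OC(C)(C)O[C@@H]1C(=O)OC | intermediate
14 | dimethyl (2R,3S)-2-(4-{2-[2-(benzyloxy)ethyl]-1,3-dithian-2-yl}but-1-en-2-yl)-2,3-dihydroxybutanedioate | C=C(CCC1(CCOCc2ccccc2)SCCCS1)[C@](O)(C(=O)OC)[C@H](O)C(=O)OC | intermediate
15 | dimethyl (2R,3S)-2-(4-{2-[2-(benzyloxy)ethyl]-1,3-dithian-2-yl}but-1-en-2-yl)-2,3-bis[(triethylsilyl)oxy]butanedioate | C=C(CCC1(CCOCc2ccccc2)SCCCS1)[C@](O[Si](CC)(CC)CC)(C(=O)OC)[C@H](O[Si](CC)(CC)CC)C(=O)OC | intermediate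
16 | dimethyl (2R,3S)-2-(4-{2-[2-(benzyloxy)ethyl]-1,3-dithian-2-yl}but-1-en-2-yl)-3-hydroxy-2-[(triethylsilyl)oxy]butanedioate | C=C(CCC1(CCOCc2ccccc2)SCCCS1)[C@](O[Si](CC)(CC)CC)(C(=O)OC)[C@H](O)C(=O)OC | intermediate
17 | dimethyl (2R,3S)-2-[7-(benzyloxy)-5-oxohept-1-en-2-yl]-3-hydroxy-2-[(triethylsilyl)oxy]butanedioate (C1 ketone, C5 methylene, C4 silyl ether, free C3 hydroxyl) | O=C(CCOCc1ccccc1)CCC(=C)[C@](O[Si](CC)(CC)CC)(C(=O)OC)[C@H](O)C(=O)OC | intermediate
18 | phenylselenenyl chloride | Cl[Se]c1ccccc1 | starting material
19 | seleniranium chloride of 17 (1-phenylseleniranium ring on C5 and its methylene carbon, either face) | O=C(CCOCc1ccccc1)CCC2(C[Se+]2c3ccccc3)[C@](O[Si](CC)(CC)CC)(C(=O)OC)[C@H](O)C(=O)OC.[Cl-] | intermediate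
20 | tetrahydrofuranylium chloride (C1=O8 oxocarbenium, C5–O8 formed, (5R), C3 hydroxyl still free) | C(COCc1ccccc1)C2=[O+][C@](C[Se]c3ccccc3)(CC2)[C@](O[Si](CC)(CC)CC)(C(=O)OC)[C@H](O)C(=O)OC.[Cl-] | intermediate
21 | dimethyl (1R,3S,4S,5R)-1-[2-(benzyloxy)ethyl]-5-[(phenylselanyl)methyl]-4-[(triethylsilyl)oxy]-2,8-dioxabicyclo[3.2.1]octane-3,4-dicarboxylate | c3ccccc3COCC[C@@]12CC[C@@](C[Se]c4ccccc4)(O1)[C@](O[Si](CC)(CC)CC)(C(=O)OC)[C@@H](C(=O)OC)O2 | intermediate
22 | selenoxide of 21 (5-[(phenylseleninyl)methyl], both configurations at selenium) | c3ccccc3COCC[C@@]12CC[C@@](C[Se](=O)c4ccccc4)(O1)[C@](O[Si](CC)(CC)CC)(C(=O)OC)[C@@H](C(=O)OC)O2 | intermediate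
23 | dimethyl (1R,3S,4S,5R)-5-[acetoxy(phenylselanyl)methyl]-1-[2-(benzyloxy)ethyl]-4-[(triethylsilyl)oxy]-2,8-dioxabicyclo[3.2.1]octane-3,4-dicarboxylate, both epimers at the new carbon | c3ccccc3COCC[C@@]12CC[C@@](C(OC(C)=O)[Se]c4ccccc4)(O1)[C@](O[Si](CC)(CC)CC)(C(=O)OC)[C@@H](C(=O)OC)O2 | intermediate
24 | dimethyl (1R,3S,4S,5R)-1-[2-(benzyloxy)ethyl]-5-formyl-4-[(triethylsilyl)oxy]-2,8-dioxabicyclo[3.2.1]octane-3,4-dicarboxylate | c3ccccc3COCC[C@@]12CC[C@@](C=O)(O1)[C@](O[Si](CC)(CC)CC)(C(=O)OC)[C@@H](C(=O)OC)O2 | intermediate
25 | (1R,3S,4S,5R)-1-[2-(benzyloxy)ethyl]-3,4-bis(methoxycarbonyl)-4-[(triethylsilyl)oxy]-2,8-dioxabicyclo[3.2.1]octane-5-carboxylic acid | c3ccccc3COCC[C@@]12CC[C@@](C(=O)O)(O1)[C@](O[Si](CC)(CC)CC)(C(=O)OC)[C@@H](C(=O)OC)O2 | intermediate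
26 | trimethyl (1R,3S,4S,5R)-1-[2-(benzyloxy)ethyl]-4-[(triethylsilyl)oxy]-2,8-dioxabicyclo[3.2.1]octane-3,4,5-tricarboxylate | c3ccccc3COCC[C@@]12CC[C@@](C(=O)OC)(O1)[C@](O[Si](CC)(CC)CC)(C(=O)OC)[C@@H](C(=O)OC)O2 | intermediate
27 | trimethyl (1R,3S,4S,5R)-1-(2-hydroxyethyl)-4-[(triethylsilyl)oxy]-2,8-dioxabicyclo[3.2.1]octane-3,4,5-tricarboxylate | OCC[C@@]12CC[C@@](C(=O)OC)(O1)[C@](O[Si](CC)(CC)CC)(C(=O)OC)[C@@H](C(=O)OC)O2 | intermediate
28 | trimethyl (1R,3S,4S,5R)-1-(2-iodoethyl)-4-[(triethylsilyl)oxy]-2,8-dioxabicyclo[3.2.1]octane-3,4,5-tricarboxylate | ICC[C@@]12CC[C@@](C(=O)OC)(O1)[C@](O[Si](CC)(CC)CC)(C(=O)OC)[C@@H](C(=O)OC)O2 | intermediate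
29 | methyl (S)-3-hydroxy-2-methylpropanoate | COC(=O)[C@@H](C)CO | starting material
30 | methyl (R)-3-iodo-2-methylpropanoate | COC(=O)[C@@H](C)CI | intermediate
31 | iodobenzene | Ic1ccccc1 | starting material
32 | [(2R)-3-methoxy-2-methyl-3-oxopropyl]zinc iodide | COC(=O)[C@@H](C)C[Zn]I | intermediate
33 | methyl (S)-2-methyl-3-phenylpropanoate | COC(=O)[C@@H](C)Cc1ccccc1 | intermediate
34 | (2S)-2-methyl-3-phenylpropanal | O=C[C@@H](C)Cc1ccccc1 | intermediate
35 | [(2S)-4,4-dibromo-2-methylbut-3-en-1-yl]benzene | BrC(Br)=C[C@@H](C)Cc1ccccc1 | intermediate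
36 | lithium (3S)-3-methyl-4-phenylbut-1-yn-1-ide | [Li]C#C[C@@H](C)Cc1ccccc1 | intermediate
37 | [(2S)-2-methylpent-3-yn-1-yl]benzene | CC#C[C@@H](C)Cc1ccccc1 | intermediate
38 | chlorobis(cyclopentadienyl)[(2E,4S)-4-methyl-5-phenylpent-2-en-2-yl]zirconium | C/C(=C\[C@@H](C)Cc1ccccc1)[Zr](Cl)(C2C=CC=C2)C3C=CC=C3 | intermediate
39 | [(2S,3E)-4-iodo-2-methylpent-3-en-1-yl]benzene | C/C(I)=C\[C@@H](C)Cc1ccccc1 | intermediate
40 | {2-[(1R,3S,4S,5R)-3,4,5-tris(methoxycarbonyl)-4-[(triethylsilyl)oxy]-2,8-dioxabicyclo[3.2.1]octan-1-yl]ethyl}zinc iodide | I[Zn]CC[C@@]12CC[C@@](C(=O)OC)(O1)[C@](O[Si](CC)(CC)CC)(C(=O)OC)[C@@H](C(=O)OC)O2 | intermediate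
41 | trimethyl (1S,3S,4S,5R)-1-[(3E,5S)-3,5-dimethyl-6-phenylhex-3-en-1-yl]-4-[(triethylsilyl)oxy]-2,8-dioxabicyclo[3.2.1]octane-3,4,5-tricarboxylate | C/C(=C\[C@@H](C)Cc1ccccc1)CC[C@@]12CC[C@@](C(=O)OC)(O1)[C@](O[Si](CC)(CC)CC)(C(=O)OC)[C@@H](C(=O)OC)O2 | intermediate
42 | trimethyl (1S,3S,4S,5R)-1-[(3E,5S)-3,5-dimethyl-6-phenylhex-3-en-1-yl]-4-hydroxy-2,8-dioxabicyclo[3.2.1]octane-3,4,5-tricarboxylate | C/C(=C\[C@@H](C)Cc1ccccc1)CC[C@@]12CC[C@@](C(=O)OC)(O1)[C@](O)(C(=O)OC)[C@@H](C(=O)OC)O2 | intermediate
43 | (1S,3S,4S,5R)-1-[(3E,5S)-3,5-dimethyl-6-phenylhex-3-en-1-yl]-4-hydroxy-2,8-dioxabicyclo[3.2.1]octane-3,4,5-tricarboxylic acid | C/C(=C\[C@@H](C)Cc1ccccc1)CC[C@@]12CC[C@@](C(=O)O)(O1)[C@](O)(C(=O)O)[C@@H](C(=O)O)O2 | target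

## Step count and least certain steps

Total: 24 steps. Longest linear sequence: 18 steps (steps 1–16, 23 and 24, from 1); the side chain (steps 17–22) joins in step 23.

**Step 10 (key step).** The most likely failure is diversion of the seleniranium ion by the C3 ester carbonyl (a five-membered closure that ends as a selenolactone once chloride removes the methyl group). The second is loss of the C4 silyl ether to the acid set free, after which O4 can ketalise. Either would lower the share of material passing through ion 20. Fallback, setting out from 17: buffered peracid epoxidation of the C5 methylene should give the spiro-epoxide F1 (O=C(CCOCc1ccccc1)CCC2(CO2)…, both C5 epimers). A catalytic Brønsted acid (CSA, CH2Cl2) would then run the oxygen version of the cascade: the ketone oxygen opens the protonated epoxide at the tertiary C5 and the C3 hydroxyl closes the ketal, giving the C5 hydroxymethyl ketal F2. Dess–Martin oxidation of F2 rejoins the route at aldehyde 24, so steps 11 and 12 are not needed. The price is that C5 is then set in the epoxidation and is no longer corrected by reversibility.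

**Step 4 (tartrate aldol).** Enolate 10 can decompose by β-elimination (opening of the dioxolane), and proton transfer from the enolisable aldehyde 8 competes with addition; both would return 9 or its fragments. Fallback, setting out from 9: deprotonation with LDA in the presence of TMSCl (internal quench) should give the silyl ketene acetal F3, which is stable towards elimination. A Mukaiyama aldol of F3 with 8 (BF3·OEt2, CH2Cl2, −78 °C), with the same approach anti to the neighbouring ester, returns to 11.

**Step 8 (differentiation of O3 and O4).** Methanolysis may fail to discriminate cleanly between the two silyl ethers, either cleaving both or leaving both, and silyl migration from O4 to O3 would give the wrong regioisomer. Fallback, setting out from 14: the secondary hydroxyl is acylated selectively (chloroacetic anhydride, pyridine, −20 °C) to the C3 chloroacetate F4. The tertiary hydroxyl is silylated (TESOTf, 2,6-lutidine) to the C3 chloroacetate C4 silyl ether F5. The chloroacetyl group is then removed with thiourea (NaHCO3, EtOH, 50 °C), which touches neither methyl esters nor silyl ether; this returns to 16.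

**Step 11 (seleno-Pummerer).** The selenoxide may be over-oxidised to the selenone, or the acetoxyselenonium ion may fragment at the C–Se bond before the α-proton is lost in this neopentyl setting. Fallback, setting out from 21: α-chlorination of the selenide with N-chlorosuccinimide (CCl4, rt), the halogenative counterpart of the Pummerer reaction, should give the α-chloro selenide F6. Hydrolysis of F6 (aq. NaHCO3, MeCN) returns to aldehyde 24.

**Step 24 (final hydrolysis).** The esters on C4 and C5 are hindered and may hydrolyse incompletely; forcing with hydroxide risks retro-aldol cleavage at the C4 carbinol. Fallback, setting out from 42 (isolated after the fluoride treatment): dealkylative cleavage by SN2 attack at the methyl carbons (LiI, pyridine, reflux, then acidification) avoids tetrahedral intermediates at the hindered acyl carbons and leads to 43. This fallback makes no new compound (F0).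

## Further compounds

F1 | step 10 | dimethyl (2S,3S)-2-{2-[5-(benzyloxy)-3-oxopentyl]oxiran-2-yl}-3-hydroxy-2-[(triethylsilyl)oxy]butanedioate (spiro-epoxide at C5, both epimers) | O=C(CCOCc1ccccc1)CCC2(CO2)[C@](O[Si](CC)(CC)CC)(C(=O)OC)[C@H](O)C(=O)OC
F2 | step 10 | dimethyl (1R,3S,4S,5S)-1-[2-(benzyloxy)ethyl]-5-(hydroxymethyl)-4-[(triethylsilyl)oxy]-2,8-dioxabicyclo[3.2.1]octane-3,4-dicarboxylate | c3ccccc3COCC[C@@]12CC[C@@](CO)(O1)[C@](O[Si](CC)(CC)CC)(C(=O)OC)[C@@H](C(=O)OC)O2
F3 | step 4 | trimethylsilyl ketene acetal of 9 (methyl (4S)-5-[methoxy(trimethylsilyloxy)methylidene]-2,2-dimethyl-1,3-dioxolane-4-carboxylate) | COC(O[Si](C)(C)C)=C1OC(C)(C)O[C@@H]1C(=O)OC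
F4 | step 8 | dimethyl (2R,3S)-2-(4-{2-[2-(benzyloxy)ethyl]-1,3-dithian-2-yl}but-1-en-2-yl)-3-(chloroacetoxy)-2-hydroxybutanedioate | C=C(CCC1(CCOCc2ccccc2)SCCCS1)[C@](O)(C(=O)OC)[C@H](OC(=O)CCl)C(=O)OC
F5 | step 8 | dimethyl (2R,3S)-2-(4-{2-[2-(benzyloxy)ethyl]-1,3-dithian-2-yl}but-1-en-2-yl)-3-(chloroacetoxy)-2-[(triethylsilyl)oxy]butanedioate | C=C(CCC1(CCOCc2ccccc2)SCCCS1)[C@](O[Si](CC)(CC)CC)(C(=O)OC)[C@H](OC(=O)CCl)C(=O)OC
F6 | step 11 | dimethyl (1R,3S,4S,5R)-1-[2-(benzyloxy)ethyl]-5-[chloro(phenylselanyl)methyl]-4-[(triethylsilyl)oxy]-2,8-dioxabicyclo[3.2.1]octane-3,4-dicarboxylate (both epimers at the new carbon) | c3ccccc3COCC[C@@]12CC[C@@](C(Cl)[Se]c4ccccc4)(O1)[C@](O[Si](CC)(CC)CC)(C(=O)OC)[C@@H](C(=O)OC)O2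
F0 | step 24 | none | none
A1 | alternative 1 | seven-membered cyclic enol ether (O2, C3, C4, C5, C6, C7, C1; C1=C7) with tert-butyl esters at C3, C4 and C5 and trimethylsilyl ethers on O4 and O5, C3, C4 and C5 as in the target | C/C(=C\[C@@H](C)Cc1ccccc1)CCC2=CC[C@@](C(=O)OC(C)(C)C)(O[Si](C)(C)C)[C@](O[Si](C)(C)C)(C(=O)OC(C)(C)C)[C@@H](C(=O)OC(C)(C)C)O2
A2 | alternative 1 | open-chain olefinic ester: O3 acylated by (4E,6S)-4,6-dimethyl-7-phenylhept-4-enoic acid, allyl group on C5, tert-butyl esters at C3, C4 and C5, trimethylsilyl ethers on O4 and O5 | C/C(=C\[C@@H](C)Cc1ccccc1)CCC(=O)O[C@H](C(=O)OC(C)(C)C)[C@@](O[Si](C)(C)C)(C(=O)OC(C)(C)C)[C@@](CC=C)(O[Si](C)(C)C)C(=O)OC(C)(C)C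
A3 | alternative 2 | trimethyl ester of the target (identical with 42) | C/C(=C\[C@@H](C)Cc1ccccc1)CC[C@@]12CC[C@@](C(=O)OC)(O1)[C@](O)(C(=O)OC)[C@@H](C(=O)OC)O2
A4 | alternative 2 | C1 ketone with C5 tertiary carbinol and C3–C4 epoxide (epoxysuccinate), C3 inverted relative to the target, all three carboxyls as methyl esters | C/C(=C\[C@@H](C)Cc1ccccc1)CCC(=O)CC[C@](O)(C(=O)OC)[C@@]1(C(=O)OC)O[C@H]1C(=O)OC
A5 | alternative 3 | 2,8-dioxabicyclo[3.2.1]oct-6-ene with p-tolylsulfonyl group on C7, silyloxyethyl stub on C1, methyl esters at C3, C4 and C5 and trimethylsilyl ether on O4 | CC(C)(C)[Si](C)(C)OCC[C@@]12C(S(=O)(=O)c3ccc(C)cc3)=C[C@@](C(=O)OC)(O1)[C@](O[Si](C)(C)C)(C(=O)OC)[C@@H](C(=O)OC)O2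
A6 | alternative 3 | C5 diazo ester: O3 acylated by 3-(tert-butyldimethylsilyloxy)propanoic acid, trimethylsilyl ether on O4, methyl esters at C3, C4 and C5 | CC(C)(C)[Si](C)(C)OCCC(=O)O[C@H](C(=O)OC)[C@@](O[Si](C)(C)C)(C(=O)OC)C(=[N+]=[N-])C(=O)OC
A7 | alternative 3 | ethynyl p-tolyl sulfone | C#CS(=O)(=O)c1ccc(C)cc1
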